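**Retrosynthetic overview**
- The last bond is the depside C(=O)–O bond, made from the ring B formyl acid and the ring A phenol by mixed-anhydride esterification.
- Both halves come from one intermediate, methyl 3-(1,3-dithian-2-yl)-2,4-dihydroxy-5,6-dimethylbenzoate: thioacetal hydrolysis gives the CHO of ring B, and Raney Ni desulfurisation gives the 3-CH3 of ring A.
- The key C–C bond is ring C3–CH(S)2. It is made by direct ortho C–H coupling in which 1,3-dithiane enters as a formyl-anion equivalent (aryloxysulfonium ylide, [2,3] shift) at a ring carbon that is itself innately nucleophilic.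
- Only one carbocycle is built: Michael–Claisen annulation of dimethyl malonate with 3-methylpent-3-en-2-one, then aromatisation. It is elaborated, split into ring A and ring B, and the two rings are joined last.

Assumption: the target has no stereocentre and no stereogenic double bond, so it is made as the achiral compound drawn; the transient stereocentres of the cyclohexenone intermediates are erased on aromatisation.

**Route**

Step 1
Reactants: 1 dimethyl malonate; 2 (E)-3-methylpent-3-en-2-one
Product: 4 methyl 2-hydroxy-5,6-dimethyl-4-oxocyclohex-2-ene-1-carboxylate, via Michael adduct 3 (not isolated)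
Conditions: NaOMe (1.1 equiv), MeOH, reflux; then aq. HCl
Reagents that add atoms: none
Why: Michael addition of the malonate anion to the enone β-carbon followed by intramolecular Claisen (Dieckmann-type) condensation of the methyl-ketone enolate onto one ester is the classical dihydroresorcylate annulation and places the two methyl groups on adjacent ring carbons next to the ester; the sp3 centres form as a mixture and are erased in step 2.

Step 2
Reactants: 4 methyl 2-hydroxy-5,6-dimethyl-4-oxocyclohex-2-ene-1-carboxylate
Product: 6 methyl 2,4-dihydroxy-5,6-dimethylbenzoate, via bromodione 5 (not isolated)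
Conditions: Br2 (1.0 equiv), DMF, 0 °C then 80 °C
Reagents that add atoms: none
Why: Bromination–dehydrobromination aromatisation, in which one equivalent of Br2 brominates the doubly activated C3 and the bis-enol of 5 then loses bromide and the C6 proton on warming; the ester is retained because decarboxylation needs much higher temperature.

Step 3
Reactants: 6 methyl 2,4-dihydroxy-5,6-dimethylbenzoate; 7 1,3-dithiane
Product: 12 methyl 3-(1,3-dithian-2-yl)-2,4-dihydroxy-5,6-dimethylbenzoate, via succinimidodithianium chloride 8 (not isolated), via aryloxysulfonium chloride 9 (not isolated), via sulfonium ylide 10 (not isolated), via dienone 11 (not isolated)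
Conditions: 7, NCS (1.2 equiv each), CH2Cl2, −70 °C; then 6, −70 °C; then Et3N, −70 °C to rt
Reagents that add atoms: none
Why: Gassman-type ortho-formylation, in which the free 4-OH displaces succinimide from the S-activated dithiane, Et3N deprotonates C2 of the dithiane to a sulfonium ylide that is a masked formyl anion, and its [2,3]-sigmatropic shift forms the C–C bond at C3, the only ortho position bearing hydrogen (a shift onto methyl-bearing C5 cannot rearomatise and reverts), before tautomerisation of the dienone restores the arene.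

Step 4
Reactants: 12 methyl 3-(1,3-dithian-2-yl)-2,4-dihydroxy-5,6-dimethylbenzoate
Product: 14 methyl 4-(benzyloxy)-3-(1,3-dithian-2-yl)-2-methoxy-5,6-dimethylbenzoate, via monobenzyl ether 13 (not isolated)
Conditions: BnBr (1.05 equiv), K2CO3, DMF, rt; then MeI (3 equiv), 50 °C
Reagents that add atoms: benzyl bromide, BrCc1ccccc1; iodomethane, CI
Why: Two-stage Williamson etherification, in which the more acidic, non-chelated 4-OH (para to the ester) is benzylated first and the ester-chelated 2-OH is then methylated by excess MeI on warming; phenoxide O-alkylation is much faster than S-alkylation of the thioacetal.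

Step 5
Reactants: 14 methyl 4-(benzyloxy)-3-(1,3-dithian-2-yl)-2-methoxy-5,6-dimethylbenzoate
Product: 15 methyl 4-hydroxy-2-methoxy-3,5,6-trimethylbenzoate
Conditions: Raney Ni (W-2, excess), H2 (1 atm), EtOH, reflux
Reagents that add atoms: none
Why: Mozingo desulfurisation cleaves both C–S bonds to leave the C3 methyl group and the same hydrogen-rich nickel hydrogenolyses the aryl benzyl ether, while the methyl ether, the ester and the fully substituted arene are inert.

Step 6
Reactants: 12 methyl 3-(1,3-dithian-2-yl)-2,4-dihydroxy-5,6-dimethylbenzoate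
Product: 16 methyl 3-formyl-2,4-dihydroxy-5,6-dimethylbenzoate
Conditions: HgCl2 (2.2 equiv), CaCO3, MeCN–H2O (4:1), reflux
Reagents that add atoms: water, O
Why: Thiophilic divalent mercury opens the thioacetal (Corey–Seebach dithiane hydrolysis) while CaCO3 buffers the acid, so the ester and phenols are untouched and the aldehyde emerges chelated between the two hydroxy groups.

Step 7
Reactants: 16 methyl 3-formyl-2,4-dihydroxy-5,6-dimethylbenzoate
Product: 17 3-formyl-2,4-dihydroxy-5,6-dimethylbenzoic acid
Conditions: KOH (8 equiv), H2O–MeOH (1:1), 70 °C, N2; then cold aq. HCl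
Reagents that add atoms: potassium hydroxide, [K+].[OH-]
Why: Saponification (BAC2 hydrolysis, helped by the ortho-phenoxide as in salicylate esters) cleaves the hindered ester, the non-enolisable aldehyde flanked by two phenoxides behaves as a vinylogous carboxylate and resists Cannizzaro reaction, and cold acidification of the formyl-deactivated acid avoids decarboxylation.

Step 8
Reactants: 15 methyl 4-hydroxy-2-methoxy-3,5,6-trimethylbenzoate; 17 3-formyl-2,4-dihydroxy-5,6-dimethylbenzoic acid
Product: 18 methyl 4-[(3-formyl-2,4-dihydroxy-5,6-dimethylbenzoyl)oxy]-2-methoxy-3,5,6-trimethylbenzoate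
Conditions: (CF3CO)2O (4 equiv), toluene, 0 °C to rt
Reagents that add atoms: none
Why: Trifluoroacetic anhydride turns the 2,6-disubstituted acid into its mixed anhydride/acylium ion, which acylates even the di-ortho-methyl phenol (the standard esterification for hindered depsides), and because both hydroxy groups of 17 are locked in hydrogen bonds to the formyl and carboxyl groups the only unchelated OH present is that of 15.

**Compound list**

1 | dimethyl malonate | COC(=O)CC(=O)OC | starting material
2 | (E)-3-methylpent-3-en-2-one | C/C=C(\C)C(C)=O | starting material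
3 | dimethyl 2-(3-methyl-4-oxopentan-2-yl)propanedioate (Michael adduct, diastereomer mixture) | COC(=O)C(C(=O)OC)C(C)C(C)C(C)=O | intermediate
4 | methyl 2-hydroxy-5,6-dimethyl-4-oxocyclohex-2-ene-1-carboxylate (enol form, diastereomer mixture) | COC(=O)C1C(O)=CC(=O)C(C)C1C | intermediate
5 | methyl 3-bromo-2-hydroxy-5,6-dimethyl-4-oxocyclohex-2-ene-1-carboxylate (diastereomer mixture) | COC(=O)C1C(O)=C(Br)C(=O)C(C)C1C | intermediate
6 | methyl 2,4-dihydroxy-5,6-dimethylbenzoate | COC(=O)c1c(O)cc(O)c(C)c1C | intermediate
7 | 1,3-dithiane | C1CSCSC1 | starting material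
8 | 1-(2,5-dioxopyrrolidin-1-yl)-1,3-dithian-1-ium chloride | O=C1CCC(=O)N1[S+]1CCCSC1.[Cl-] | intermediate
9 | 1-[5-hydroxy-4-(methoxycarbonyl)-2,3-dimethylphenoxy]-1,3-dithian-1-ium chloride | COC(=O)c1c(O)cc(O[S+]2CCCSC2)c(C)c1C.[Cl-] | intermediate
10 | 1-[5-hydroxy-4-(methoxycarbonyl)-2,3-dimethylphenoxy]-1,3-dithian-1-ium-2-ide | COC(=O)c1c(O)cc(O[S+]2CCCS[CH-]2)c(C)c1C | intermediate
11 | methyl 3-(1,3-dithian-2-yl)-2-hydroxy-5,6-dimethyl-4-oxocyclohexa-1,5-diene-1-carboxylate (racemic, transient) | COC(=O)C1=C(O)C(C2SCCCS2)C(=O)C(C)=C1C | intermediate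
12 | methyl 3-(1,3-dithian-2-yl)-2,4-dihydroxy-5,6-dimethylbenzoate | COC(=O)c1c(O)c(C2SCCCS2)c(O)c(C)c1C | intermediate
13 | methyl 4-(benzyloxy)-3-(1,3-dithian-2-yl)-2-hydroxy-5,6-dimethylbenzoate | COC(=O)c1c(O)c(C2SCCCS2)c(OCc3ccccc3)c(C)c1C | intermediate
14 | methyl 4-(benzyloxy)-3-(1,3-dithian-2-yl)-2-methoxy-5,6-dimethylbenzoate | COC(=O)c1c(OC)c(C2SCCCS2)c(OCc3ccccc3)c(C)c1C | intermediate
15 | methyl 4-hydroxy-2-methoxy-3,5,6-trimethylbenzoate | COC(=O)c1c(OC)c(C)c(O)c(C)c1C | intermediate
16 | methyl 3-formyl-2,4-dihydroxy-5,6-dimethylbenzoate | COC(=O)c1c(O)c(C=O)c(O)c(C)c1C | intermediate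
17 | 3-formyl-2,4-dihydroxy-5,6-dimethylbenzoic acid | OC(=O)c1c(O)c(C=O)c(O)c(C)c1C | intermediate
18 | methyl 4-[(3-formyl-2,4-dihydroxy-5,6-dimethylbenzoyl)oxy]-2-methoxy-3,5,6-trimethylbenzoate | COC(=O)c1c(C)c(C)c(OC(=O)c2c(C)c(C)c(O)c(C=O)c2O)c(C)c1OC | target

**Summary**

Total steps: 8. Longest linear sequence: 6 (steps 1, 2, 3, 4, 5, 8 or steps 1, 2, 3, 6, 7, 8).

The three steps most likely to fail are steps 3, 7 and 8.

The ylide rearrangement of step 3 may give low conversion or ring chlorination on this ester-deactivated resorcinol. The fallback keeps the formyl-anion logic but moves it to a cross-coupling. It sets out from 6, which is brominated at its only free position (NBS, MeCN, 0 °C) to methyl 3-bromo-2,4-dihydroxy-5,6-dimethylbenzoate F1. Both phenols are capped (MOMCl, iPr2NEt, CH2Cl2) to give methyl 3-bromo-2,4-bis(methoxymethoxy)-5,6-dimethylbenzoate F2. F2 is coupled with nitromethane as the formyl-anion equivalent (Pd2(dba)3, XPhos, Cs2CO3, MeNO2, 50 °C) to methyl 2,4-bis(methoxymethoxy)-5,6-dimethyl-3-(nitromethyl)benzoate F3. A Nef reaction (NaOMe, MeOH, then cold aq. H2SO4) and warming with aq. HCl in THF to remove the MOM groups bring the material back to the route at 16. The portion needed for ring A is thioacetalised (propane-1,3-dithiol, BF3·OEt2, CH2Cl2) to 12.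

The saponification of step 7 may degrade the aldehyde in hot alkali or lose CO2 on acidification. The fallback changes the order so that the ester is cleaved while the aldehyde is still masked and the free formyl acid never appears. It sets out from 12, which is saponified (KOH, H2O–DMSO, 80 °C) to 3-(1,3-dithian-2-yl)-2,4-dihydroxy-5,6-dimethylbenzoic acid F4. F4 is joined to 15 with (CF3CO)2O in toluene to give methyl 4-{[3-(1,3-dithian-2-yl)-2,4-dihydroxy-5,6-dimethylbenzoyl]oxy}-2-methoxy-3,5,6-trimethylbenzoate F5. The thioacetal is then opened last (HgCl2, CaCO3, aq. MeCN) and the route is rejoined at 18.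

The esterification of step 8 may give oligomers through the 4-OH of the unprotected acid. The fallback protects that hydroxyl. It sets out from 16, which is benzylated selectively at the 4-OH (BnBr, K2CO3, acetone, reflux) to methyl 4-(benzyloxy)-3-formyl-2-hydroxy-5,6-dimethylbenzoate F6. Saponification (KOH, H2O–DMSO, 80 °C) gives 4-(benzyloxy)-3-formyl-2-hydroxy-5,6-dimethylbenzoic acid F7. Coupling with 15 under (CF3CO)2O in toluene gives methyl 4-{[4-(benzyloxy)-3-formyl-2-hydroxy-5,6-dimethylbenzoyl]oxy}-2-methoxy-3,5,6-trimethylbenzoate F8. Hydrogenolysis (H2, Pd/C, EtOAc, rt) then rejoins the route at 18.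

**Further compounds**

F1 | step 3 | methyl 3-bromo-2,4-dihydroxy-5,6-dimethylbenzoate | COC(=O)c1c(O)c(Br)c(O)c(C)c1C
F2 | step 3 | methyl 3-bromo-2,4-bis(methoxymethoxy)-5,6-dimethylbenzoate | COC(=O)c1c(OCOC)c(Br)c(OCOC)c(C)c1C
F3 | step 3 | methyl 2,4-bis(methoxymethoxy)-5,6-dimethyl-3-(nitromethyl)benzoate | COC(=O)c1c(OCOC)c(C[N+](=O)[O-])c(OCOC)c(C)c1C
F4 | step 7 | 3-(1,3-dithian-2-yl)-2,4-dihydroxy-5,6-dimethylbenzoic acid | OC(=O)c1c(O)c(C2SCCCS2)c(O)c(C)c1C
F5 | step 7 | methyl 4-{[3-(1,3-dithian-2-yl)-2,4-dihydroxy-5,6-dimethylbenzoyl]oxy}-2-methoxy-3,5,6-trimethylbenzoate | COC(=O)c1c(C)c(C)c(OC(=O)c2c(C)c(C)c(O)c(C3SCCCS3)c2O)c(C)c1OC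
F6 | step 8 | methyl 4-(benzyloxy)-3-formyl-2-hydroxy-5,6-dimethylbenzoate | COC(=O)c1c(O)c(C=O)c(OCc2ccccc2)c(C)c1C
F7 | step 8 | 4-(benzyloxy)-3-formyl-2-hydroxy-5,6-dimethylbenzoic acid | OC(=O)c1c(O)c(C=O)c(OCc2ccccc2)c(C)c1C
F8 | step 8 | methyl 4-{[4-(benzyloxy)-3-formyl-2-hydroxy-5,6-dimethylbenzoyl]oxy}-2-methoxy-3,5,6-trimethylbenzoate | COC(=O)c1c(C)c(C)c(OC(=O)c2c(C)c(C)c(OCc3ccccc3)c(C=O)c2O)c(C)c1OC
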